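**Retrosynthetic overview**

- Feature: in ring A of the chlorinated isoflavone unit (unit 1), the ring oxygen O1 on C8a, the chlorine on C8 and the oxygen on C7 are contiguous. The O1–C8a and C8–Cl bonds are both made from one aryl bromide through an aryne across C8–C8a, captured first by a tethered β-ketoaldehyde enolate oxygen (closing the pyranone of unit 1) and then by a Cl+ donor.
- The cyclisation precursor is an α-formyl deoxybenzoin: formyl carbon by Claisen formylation, CO–CH2 bond by benzyl Grignard addition to 2-bromo-4,6-dimethoxybenzaldehyde and oxidation, diaryl ether first by SNAr of 2,4,6-trimethoxyphenol on 4-fluorobenzaldehyde.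
- Unit 2 is then grown on the trimethoxyphenoxy ring: Friedel–Crafts acylation (C4–C4a), chelation-controlled ortho-demethylation (frees O1), one-carbon closure with DMF-DMA, and global demethylation last.
- Ring order: diaryl ether, then pyranone of unit 1 (aryne step), then pyranone of unit 2.

Key step: step 8

Remark: LiTMP is used as a preformed solution; carbinol 10 is a racemate whose only stereocentre is removed in step 6, and the target has no stereocentre.

**Step 1**
Reactants: 1 1-bromo-3,5-dimethoxybenzene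
Product: 3 2-bromo-4,6-dimethoxybenzaldehyde, via aryl iminium chloride 2 (not isolated)
Conditions: POCl3, DMF, 0 → 90 °C; then ice-water
Reagents that add atoms: N,N-dimethylformamide, CN(C)C=O; water, O
Why: Vilsmeier–Haack formylation should attack the position para to one methoxy group and ortho to the other (next to bromine) in preference to the position flanked by both methoxy groups, and hydrolysis of iminium salt 2 releases the aldehyde.

**Step 2**
Reactants: 4 2,4,6-trimethoxyphenol; 5 4-fluorobenzaldehyde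
Product: 6 4-(2,4,6-trimethoxyphenoxy)benzaldehyde
Conditions: K2CO3, DMF, 110 °C, argon (degassed)
Reagents that add atoms: none
Why: Nucleophilic aromatic substitution (SNAr) in which the para-formyl group activates fluoride towards the potassium phenoxide of 4, air being excluded because this electron-rich phenoxide is easily oxidised.

**Step 3**
Reactants: 6 4-(2,4,6-trimethoxyphenoxy)benzaldehyde
Product: 7 [4-(2,4,6-trimethoxyphenoxy)phenyl]methanol
Conditions: NaBH4, MeOH/THF, 0 °C
Reagents that add atoms: none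
Why: Hydride reduction of the aldehyde, to which the aryl ethers are inert.

**Step 4**
Reactants: 7 [4-(2,4,6-trimethoxyphenoxy)phenyl]methanol
Product: 8 2-[4-(chloromethyl)phenoxy]-1,3,5-trimethoxybenzene
Conditions: SOCl2, pyridine, CH2Cl2, 0 °C
Reagents that add atoms: thionyl chloride, O=S(Cl)Cl
Why: Chlorination of the benzylic alcohol through its chlorosulfite, with pyridine taking up HCl so that the electron-rich trimethoxyphenoxy ring is not alkylated by the benzylic electrophile under acid.

**Step 5**
Reactants: 8 2-[4-(chloromethyl)phenoxy]-1,3,5-trimethoxybenzene; 3 2-bromo-4,6-dimethoxybenzaldehyde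
Product: 10 rac-1-(2-bromo-4,6-dimethoxyphenyl)-2-[4-(2,4,6-trimethoxyphenoxy)phenyl]ethan-1-ol, via benzylmagnesium chloride 9 (not isolated)
Conditions: Mg turnings, 2-MeTHF, 0 °C (slow addition of 8); then 3, −20 → 0 °C; aq. NH4Cl
Reagents that add atoms: none
Why: Grignard formation (slow addition over excess Mg keeps Wurtz coupling down) and 1,2-addition to the aldehyde, the aryl bromide being inert to a benzylic magnesium reagent at this temperature; the carbinol centre forms as a racemate and is removed in step 6.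

**Step 6**
Reactants: 10 rac-1-(2-bromo-4,6-dimethoxyphenyl)-2-[4-(2,4,6-trimethoxyphenoxy)phenyl]ethan-1-ol
Product: 11 1-(2-bromo-4,6-dimethoxyphenyl)-2-[4-(2,4,6-trimethoxyphenoxy)phenyl]ethan-1-one
Conditions: Dess–Martin periodinane (1.2 equiv), CH2Cl2, 0 °C → rt
Reagents that add atoms: none
Why: Dess–Martin oxidation of the secondary benzylic alcohol to the ketone, with only a slight excess of oxidant so that the activated methylene is not carried on to the 1,2-diketone.

**Step 7**
Reactants: 11 1-(2-bromo-4,6-dimethoxyphenyl)-2-[4-(2,4,6-trimethoxyphenoxy)phenyl]ethan-1-one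
Product: 12 (Z)-1-(2-bromo-4,6-dimethoxyphenyl)-3-hydroxy-2-[4-(2,4,6-trimethoxyphenoxy)phenyl]prop-2-en-1-one
Conditions: NaH, HCO2Et, THF, 0 °C → rt; then AcOH, H2O, 0 °C
Reagents that add atoms: ethyl formate, CCOC=O
Why: Crossed Claisen condensation at the only enolisable position, driven by formation of the stabilised β-ketoaldehyde enolate, whose acidification gives the hydrogen-bonded (Z)-enol.

**Step 8**
Reactants: 12 (Z)-1-(2-bromo-4,6-dimethoxyphenyl)-3-hydroxy-2-[4-(2,4,6-trimethoxyphenoxy)phenyl]prop-2-en-1-one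
Product: 15 8-chloro-5,7-dimethoxy-3-[4-(2,4,6-trimethoxyphenoxy)phenyl]chromen-4-one, via lithium enolate aryne 13 (not isolated), via 8-lithiochromone 14 (not isolated)
Conditions: lithium 2,2,6,6-tetramethylpiperidide (LiTMP, 2.2 equiv), THF, −78 → −30 °C; then C2Cl6, −78 °C → rt
Reagents that add atoms: hexachloroethane, ClC(Cl)(Cl)C(Cl)(Cl)Cl
Why: Proposed new method: the first equivalent of LiTMP forms the lithium enolate, the second removes the one hydrogen ortho to bromine (between Br and the 4-methoxy group, the most acidic ring position), and loss of LiBr on warming gives aryne 13 across the future C8–C8a bond. After rotation about the C3–C4 bond out of the lithium chelate, the (Z)-enolate oxygen adds in the plane of the aryne to C8a and closes the pyranone by 6-exo O-arylation (O1–C8a); attack at C8 would need a meta-bridged seven-membered ring and is excluded. C8a is also the electronically favoured terminus, because the charge then develops at C8 beside the inductively withdrawing C7 methoxy group, giving the 2,6-dioxygenated aryllithium 14, which C2Cl6 chlorinates (C8–Cl). Closest known reaction types: base-mediated aryne cyclisations of tethered oxygen nucleophiles with electrophilic trapping of the aryllithium formed, and nucleophile/halogen 1,2-difunctionalisation of arynes; a β-ketoaldehyde enolate as the tethered nucleophile and a chromone as the product lie outside them. No stereocentre is formed. The step needs site-selective aryne formation, intramolecular capture and an intact C2–H: the single ortho hydrogen of the bromide fixes the aryne, the tether and the methoxy group fix its capture, and 2.2 equivalents of base at low temperature with C2Cl6 added only after cyclisation leave no amide to attack H-2 or the chlorinating agent.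

**Step 9**
Reactants: 15 8-chloro-5,7-dimethoxy-3-[4-(2,4,6-trimethoxyphenoxy)phenyl]chromen-4-one; 16 4-methoxyphenylacetyl chloride
Product: 17 8-chloro-5,7-dimethoxy-3-(4-{2,4,6-trimethoxy-3-[(4-methoxyphenyl)acetyl]phenoxy}phenyl)chromen-4-one
Conditions: SnCl4 (3 equiv), CH2Cl2, −20 → 0 °C
Reagents that add atoms: none
Why: Friedel–Crafts acylation at one of the two equivalent free positions of the tetra-oxygenated ring (ortho, ortho and para to three methoxy groups), by far the most nucleophilic arene in 15, since ring A of the chromone is deactivated by the SnCl4-bound pyranone carbonyl and the chlorine, and the new ketone shuts the ring down against a second acylation.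

**Step 10**
Reactants: 17 8-chloro-5,7-dimethoxy-3-(4-{2,4,6-trimethoxy-3-[(4-methoxyphenyl)acetyl]phenoxy}phenyl)chromen-4-one
Product: 18 8-chloro-5-hydroxy-3-(4-{2-hydroxy-4,6-dimethoxy-3-[(4-methoxyphenyl)acetyl]phenoxy}phenyl)-7-methoxychromen-4-one
Conditions: BCl3 (4 equiv), CH2Cl2, −78 → 0 °C; then MeOH, H2O
Reagents that add atoms: none
Why: Chelation-controlled ether cleavage in which BCl3 bound to a carbonyl oxygen reaches an ortho or peri methoxy oxygen through a six-membered chelate and chloride removes the methyl group, which at the chromone takes the 5-methoxy group and at the new ketone should take the methoxy group wedged between the ketone and the aryloxy substituent (twisted out of plane, hence the more basic oxygen) rather than the one with a free ortho position, in line with the known preferential cleavage of the doubly flanked ortho-methoxy group in 2,3,4,6-tetraoxygenated aryl ketones, the second ortho ether being spared at 0 °C once the ketone oxygen is held in the first boron chelate.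

**Step 11**
Reactants: 18 8-chloro-5-hydroxy-3-(4-{2-hydroxy-4,6-dimethoxy-3-[(4-methoxyphenyl)acetyl]phenoxy}phenyl)-7-methoxychromen-4-one
Product: 20 8-chloro-3-(4-{[5,7-dimethoxy-3-(4-methoxyphenyl)-4-oxochromen-8-yl]oxy}phenyl)-5-hydroxy-7-methoxychromen-4-one, via enaminone 19 (not isolated)
Conditions: DMF-DMA, toluene, 80 °C
Reagents that add atoms: N,N-dimethylformamide dimethyl acetal, COC(OC)N(C)C
Why: Condensation of the activated methylene with DMF-DMA to enaminone 19 and addition–elimination of the neighbouring phenol with loss of dimethylamine (the standard deoxybenzoin-to-isoflavone closure), while the chelated 5-hydroxyl of unit 1 has no partner and stays free, and any O-methylation there would be erased in step 12.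

**Step 12**
Reactants: 20 8-chloro-3-(4-{[5,7-dimethoxy-3-(4-methoxyphenyl)-4-oxochromen-8-yl]oxy}phenyl)-5-hydroxy-7-methoxychromen-4-one
Product: 21 Bisoflavolin I
Conditions: BBr3 (excess), CH2Cl2, −78 °C → rt; then MeOH, H2O
Reagents that add atoms: none
Why: BBr3 cleavage of the four remaining aryl methyl ethers by bromide attack at methyl, which leaves the diaryl ether, the aryl chloride and both pyranones untouched because they offer no sp3 carbon, and the anhydrous medium avoids the pyranone opening that would allow a Wessely–Moser-type 6/8 isomerisation.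

**Compound list**

1 | 1-bromo-3,5-dimethoxybenzene | COc1cc(Br)cc(OC)c1 | starting material
2 | N-[(2-bromo-4,6-dimethoxyphenyl)methylidene]-N-methylmethanaminium chloride | C[N+](C)=Cc1c(Br)cc(OC)cc1OC.[Cl-] | intermediate
3 | 2-bromo-4,6-dimethoxybenzaldehyde | O=Cc1c(Br)cc(OC)cc1OC | intermediate
4 | 2,4,6-trimethoxyphenol | COc1cc(OC)c(O)c(OC)c1 | starting material
5 | 4-fluorobenzaldehyde | O=Cc1ccc(F)cc1 | starting material
6 | 4-(2,4,6-trimethoxyphenoxy)benzaldehyde | O=Cc1ccc(Oc2c(OC)cc(OC)cc2OC)cc1 | intermediate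
7 | [4-(2,4,6-trimethoxyphenoxy)phenyl]methanol | OCc1ccc(Oc2c(OC)cc(OC)cc2OC)cc1 | intermediate
8 | 2-[4-(chloromethyl)phenoxy]-1,3,5-trimethoxybenzene | ClCc1ccc(Oc2c(OC)cc(OC)cc2OC)cc1 | intermediate
9 | [4-(2,4,6-trimethoxyphenoxy)benzyl]magnesium chloride | Cl[Mg]Cc1ccc(Oc2c(OC)cc(OC)cc2OC)cc1 | intermediate
10 | rac-1-(2-bromo-4,6-dimethoxyphenyl)-2-[4-(2,4,6-trimethoxyphenoxy)phenyl]ethan-1-ol | OC(Cc1ccc(Oc2c(OC)cc(OC)cc2OC)cc1)c1c(Br)cc(OC)cc1OC | intermediate
11 | 1-(2-bromo-4,6-dimethoxyphenyl)-2-[4-(2,4,6-trimethoxyphenoxy)phenyl]ethan-1-one | O=C(Cc1ccc(Oc2c(OC)cc(OC)cc2OC)cc1)c1c(Br)cc(OC)cc1OC | intermediate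
12 | (Z)-1-(2-bromo-4,6-dimethoxyphenyl)-3-hydroxy-2-[4-(2,4,6-trimethoxyphenoxy)phenyl]prop-2-en-1-one | O/C=C(\C(=O)c1c(Br)cc(OC)cc1OC)c1ccc(Oc2c(OC)cc(OC)cc2OC)cc1 | intermediate
13 | lithium (Z)-3-(2,3-didehydro-4,6-dimethoxyphenyl)-3-oxo-2-[4-(2,4,6-trimethoxyphenoxy)phenyl]prop-1-en-1-olate | [Li]O/C=C(\C(=O)C1=C(OC)C=C(OC)C#C1)c1ccc(Oc2c(OC)cc(OC)cc2OC)cc1 | intermediate
14 | 8-lithio-5,7-dimethoxy-3-[4-(2,4,6-trimethoxyphenoxy)phenyl]chromen-4-one | O=c1c(-c2ccc(Oc3c(OC)cc(OC)cc3OC)cc2)coc2c([Li])c(OC)cc(OC)c12 | intermediate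
15 | 8-chloro-5,7-dimethoxy-3-[4-(2,4,6-trimethoxyphenoxy)phenyl]chromen-4-one | O=c1c(-c2ccc(Oc3c(OC)cc(OC)cc3OC)cc2)coc2c(Cl)c(OC)cc(OC)c12 | intermediate
16 | 4-methoxyphenylacetyl chloride | COc1ccc(CC(Cl)=O)cc1 | starting material
17 | 8-chloro-5,7-dimethoxy-3-(4-{2,4,6-trimethoxy-3-[(4-methoxyphenyl)acetyl]phenoxy}phenyl)chromen-4-one | O=c1c(-c2ccc(Oc3c(OC)c(C(=O)Cc4ccc(OC)cc4)c(OC)cc3OC)cc2)coc2c(Cl)c(OC)cc(OC)c12 | intermediate
18 | 8-chloro-5-hydroxy-3-(4-{2-hydroxy-4,6-dimethoxy-3-[(4-methoxyphenyl)acetyl]phenoxy}phenyl)-7-methoxychromen-4-one | O=c1c(-c2ccc(Oc3c(O)c(C(=O)Cc4ccc(OC)cc4)c(OC)cc3OC)cc2)coc2c(Cl)c(OC)cc(O)c12 | intermediate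
19 | 8-chloro-3-[4-(3-{(E)-3-(dimethylamino)-2-(4-methoxyphenyl)prop-2-enoyl}-2-hydroxy-4,6-dimethoxyphenoxy)phenyl]-5-hydroxy-7-methoxychromen-4-one | O=c1c(-c2ccc(Oc3c(O)c(C(=O)/C(=C/N(C)C)c4ccc(OC)cc4)c(OC)cc3OC)cc2)coc2c(Cl)c(OC)cc(O)c12 | intermediate
20 | 8-chloro-3-(4-{[5,7-dimethoxy-3-(4-methoxyphenyl)-4-oxochromen-8-yl]oxy}phenyl)-5-hydroxy-7-methoxychromen-4-one | O=c1c(-c2ccc(Oc3c(OC)cc(OC)c4c(=O)c(-c5ccc(OC)cc5)coc34)cc2)coc2c(Cl)c(OC)cc(O)c12 | intermediate
21 | Bisoflavolin I, 8-chloro-3-(4-{[5,7-dihydroxy-3-(4-hydroxyphenyl)-4-oxochromen-8-yl]oxy}phenyl)-5,7-dihydroxychromen-4-one | O=c1c(-c2ccc(Oc3c(O)cc(O)c4c(=O)c(-c5ccc(O)cc5)coc34)cc2)coc2c(Cl)c(O)cc(O)c12 | target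

**Step count and risks**

Total step count: 12. Longest linear sequence: 11 steps (steps 2 to 12, from 2,4,6-trimethoxyphenol and 4-fluorobenzaldehyde); step 1 is a one-step branch that joins at step 5.

Steps most likely to fail:

1. Step 8 (proposed new method). Possible failures: metalation at a ring hydrogen other than the one beside bromine; capture of the aryne between molecules (by amide or a second enolate) instead of within; protonation of the aryllithium before chlorination, so that the chlorine is lost; attack of surplus base at H-2 with opening of the pyranone. The fallback uses known chemistry, sets out from aldehyde 3 and comes back at 15; it puts the chlorine in first and closes the ring without an aryne. Electrophilic chlorination of 3 (NCS, MeCN) at the only remaining position para to a methoxy group should give 2-bromo-3-chloro-4,6-dimethoxybenzaldehyde F1. Addition of Grignard reagent 9 as in step 5 gives rac-1-(2-bromo-3-chloro-4,6-dimethoxyphenyl)-2-[4-(2,4,6-trimethoxyphenoxy)phenyl]ethan-1-ol F2. Dess–Martin oxidation gives 1-(2-bromo-3-chloro-4,6-dimethoxyphenyl)-2-[4-(2,4,6-trimethoxyphenoxy)phenyl]ethan-1-one F3. Claisen formylation (NaH, HCO2Et) gives (Z)-1-(2-bromo-3-chloro-4,6-dimethoxyphenyl)-3-hydroxy-2-[4-(2,4,6-trimethoxyphenoxy)phenyl]prop-2-en-1-one F4. Copper-catalysed intramolecular O-arylation of the enolate at the C–Br bond (copper iodide CuI, 1,10-phenanthroline, K2CO3, DMF, 100 °C; Ullmann type, assisted by the ortho carbonyl) then closes the pyranone and gives 15 with chlorine already on C8.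

2. Step 10. Possible failures: cleavage of the unflanked ortho methoxy group instead of the flanked one (which after closure would give the 6-aryloxy isomer of unit 2), or of both. The fallback sets out from 17 and comes back at 21; it gives up selective demethylation and differentiates the two oxygens by steric protection. Excess BCl3 at room temperature removes both ortho methoxy groups of the ketone and the chromone 5-methyl group, giving 8-chloro-3-(4-{2,4-dihydroxy-6-methoxy-3-[(4-methoxyphenyl)acetyl]phenoxy}phenyl)-5-hydroxy-7-methoxychromen-4-one F5. TBSCl and imidazole (DMF, 0 °C) should silylate only the hydroxyl that has a free ortho position, the other two being either wedged between ketone and aryloxy group or locked in the chromone chelate, giving 3-(4-{4-[(tert-butyldimethylsilyl)oxy]-2-hydroxy-6-methoxy-3-[(4-methoxyphenyl)acetyl]phenoxy}phenyl)-8-chloro-5-hydroxy-7-methoxychromen-4-one F6. DMF-DMA then closes the pyranone through the remaining flanked hydroxyl by way of the (E)-enaminone of F6, 3-[4-(4-[(tert-butyldimethylsilyl)oxy]-3-{(E)-3-(dimethylamino)-2-(4-methoxyphenyl)prop-2-enoyl}-2-hydroxy-6-methoxyphenoxy)phenyl]-8-chloro-5-hydroxy-7-methoxychromen-4-one F7, which is not isolated, to give 3-[4-({5-[(tert-butyldimethylsilyl)oxy]-7-methoxy-3-(4-methoxyphenyl)-4-oxochromen-8-yl}oxy)phenyl]-8-chloro-5-hydroxy-7-methoxychromen-4-one F8. BBr3 removes the silyl group together with the three remaining methyl ethers and gives 21.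

3. Step 9. Possible failures: sequestration of the Lewis acid by the pyranone carbonyl with stalled conversion; loss of CO from the arylacetyl cation so that the ring is benzylated instead of acylated; premature ether cleavage. The fallback sets out from 15 and comes back at 17; it replaces the acylium electrophile by a nitrilium one (Hoesch reaction). 4-Methoxyphenylacetonitrile, ZnCl2 and HCl gas in Et2O/CH2Cl2 at 0 °C should give the ketiminium salt 1-{3-[4-(8-chloro-5,7-dimethoxy-4-oxochromen-3-yl)phenoxy]-2,4,6-trimethoxyphenyl}-2-(4-methoxyphenyl)ethan-1-iminium chloride F9, which is hydrolysed in warm water to ketone 17.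

**Further compounds**

F1 | step 8 | 2-bromo-3-chloro-4,6-dimethoxybenzaldehyde | O=Cc1c(Br)c(Cl)c(OC)cc1OC
F2 | step 8 | rac-1-(2-bromo-3-chloro-4,6-dimethoxyphenyl)-2-[4-(2,4,6-trimethoxyphenoxy)phenyl]ethan-1-ol | OC(Cc1ccc(Oc2c(OC)cc(OC)cc2OC)cc1)c1c(Br)c(Cl)c(OC)cc1OC
F3 | step 8 | 1-(2-bromo-3-chloro-4,6-dimethoxyphenyl)-2-[4-(2,4,6-trimethoxyphenoxy)phenyl]ethan-1-one | O=C(Cc1ccc(Oc2c(OC)cc(OC)cc2OC)cc1)c1c(Br)c(Cl)c(OC)cc1OC
F4 | step 8 | (Z)-1-(2-bromo-3-chloro-4,6-dimethoxyphenyl)-3-hydroxy-2-[4-(2,4,6-trimethoxyphenoxy)phenyl]prop-2-en-1-one | O/C=C(\C(=O)c1c(Br)c(Cl)c(OC)cc1OC)c1ccc(Oc2c(OC)cc(OC)cc2OC)cc1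
F5 | step 10 | 8-chloro-3-(4-{2,4-dihydroxy-6-methoxy-3-[(4-methoxyphenyl)acetyl]phenoxy}phenyl)-5-hydroxy-7-methoxychromen-4-one | O=c1c(-c2ccc(Oc3c(O)c(C(=O)Cc4ccc(OC)cc4)c(O)cc3OC)cc2)coc2c(Cl)c(OC)cc(O)c12
F6 | step 10 | 3-(4-{4-[(tert-butyldimethylsilyl)oxy]-2-hydroxy-6-methoxy-3-[(4-methoxyphenyl)acetyl]phenoxy}phenyl)-8-chloro-5-hydroxy-7-methoxychromen-4-one | O=c1c(-c2ccc(Oc3c(O)c(C(=O)Cc4ccc(OC)cc4)c(O[Si](C)(C)C(C)(C)C)cc3OC)cc2)coc2c(Cl)c(OC)cc(O)c12
F7 | step 10 | 3-[4-(4-[(tert-butyldimethylsilyl)oxy]-3-{(E)-3-(dimethylamino)-2-(4-methoxyphenyl)prop-2-enoyl}-2-hydroxy-6-methoxyphenoxy)phenyl]-8-chloro-5-hydroxy-7-methoxychromen-4-one | O=c1c(-c2ccc(Oc3c(O)c(C(=O)/C(=C/N(C)C)c4ccc(OC)cc4)c(O[Si](C)(C)C(C)(C)C)cc3OC)cc2)coc2c(Cl)c(OC)cc(O)c12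
F8 | step 10 | 3-[4-({5-[(tert-butyldimethylsilyl)oxy]-7-methoxy-3-(4-methoxyphenyl)-4-oxochromen-8-yl}oxy)phenyl]-8-chloro-5-hydroxy-7-methoxychromen-4-one | O=c1c(-c2ccc(Oc3c(OC)cc(O[Si](C)(C)C(C)(C)C)c4c(=O)c(-c5ccc(OC)cc5)coc34)cc2)coc2c(Cl)c(OC)cc(O)c12
F9 | step 9 | 1-{3-[4-(8-chloro-5,7-dimethoxy-4-oxochromen-3-yl)phenoxy]-2,4,6-trimethoxyphenyl}-2-(4-methoxyphenyl)ethan-1-iminium chloride | O=c1c(-c2ccc(Oc3c(OC)c(C(=[NH2+])Cc4ccc(OC)cc4)c(OC)cc3OC)cc2)coc2c(Cl)c(OC)cc(OC)c12.[Cl-]
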